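Ring C is cut at C3–C4. C3 (bearing the methoxy oxygen) and C4 (the carbonyl carbon) are neighbouring oxygenated carbons, so both can be traced back to aldehyde carbons and joined by a reductive ketyl (pinacol) coupling. In one operation SmI2 forms C3–C4 and closes ring C as a flavan-3,4-diol, which two oxidations and enolisation through H-2 turn into the flavonol; no stereocontrol is needed. The precursor is a ring A benzaldehyde (future C4) carrying benzyl ethers at O5 and O7, an allyl ether at O8 and, on the ortho oxygen O1, a 1-phenyl-2-oxoethyl group (future C2 and C3).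

Key step: step 9

Assumption: 3,5-bis(benzyloxy)phenol (1) and (R)-2-methylbutanoic acid (19) are taken as purchasable, and bromo ester 10 is used as the racemate because its stereocentre becomes sp2.

Step 1
Reactants: 1 3,5-bis(benzyloxy)phenol
Product: 2 1,3-bis(benzyloxy)-5-(methoxymethoxy)benzene
Conditions: NaH, MOMCl, DMF, 0 °C to rt
Reagents that add atoms: chloromethyl methyl ether, COCCl
Why: Williamson-type O-alkylation of the phenoxide installs a MOM acetal that acts as the chelating director in the next step and is later removed without touching benzyl or allyl ethers.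

Step 2
Reactants: 2 1,3-bis(benzyloxy)-5-(methoxymethoxy)benzene
Product: 5 2,4-bis(benzyloxy)-6-(methoxymethoxy)phenol, via aryllithium 3 (not isolated), via dimethyl arylboronate 4 (not isolated)
Conditions: n-BuLi, THF, 0 °C; B(OMe)3, −78 °C to rt; AcOH, 30% aq. H2O2, 0 °C to rt
Reagents that add atoms: hydrogen peroxide, OO
Why: Directed ortho-metalation followed by borylation and oxidative C–B to C–O exchange should place the new oxygen (future O8) at one of the two equivalent positions between the chelating OMOM group and a benzyloxy group, which are favoured over the position flanked only by the two weaker benzyloxy directors.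

Step 3
Reactants: 5 2,4-bis(benzyloxy)-6-(methoxymethoxy)phenol
Product: 6 2-(allyloxy)-1,5-bis(benzyloxy)-3-(methoxymethoxy)benzene
Conditions: allyl bromide, K2CO3, DMF, rt
Reagents that add atoms: allyl bromide, C=CCBr
Why: Williamson ether synthesis caps O8 with an allyl group, which tolerates hydride, oxidants, SmI2 and base and can later be removed by zerovalent palladium in the presence of benzyl ethers.

Step 4
Reactants: 6 2-(allyloxy)-1,5-bis(benzyloxy)-3-(methoxymethoxy)benzene
Product: 7 2-(allyloxy)-3,5-bis(benzyloxy)phenol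
Conditions: HCl (cat.), MeOH, 50 °C
Reagents that add atoms: none
Why: Acid-catalysed acetal exchange with methanol cleaves only the MOM ether and frees the phenol that becomes O1, while allyl and benzyl ethers are stable to dilute acid.

Step 5
Reactants: 7 2-(allyloxy)-3,5-bis(benzyloxy)phenol
Product: 9 3-(allyloxy)-4,6-bis(benzyloxy)-2-hydroxybenzaldehyde, via hydroxymethyl phenol 8 (not isolated)
Conditions: MgCl2, Et3N, (CH2O)n, MeCN, reflux
Reagents that add atoms: paraformaldehyde (formaldehyde), C=O
Why: Magnesium-mediated ortho-formylation (Casnati–Skattebøl reaction) delivers formaldehyde from the magnesium phenoxide to the only free ortho position, and the hydroxymethyl phenol is oxidised in the flask by hydride transfer to a second formaldehyde.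

Step 6
Reactants: 9 3-(allyloxy)-4,6-bis(benzyloxy)-2-hydroxybenzaldehyde; 10 methyl 2-bromo-2-phenylacetate (racemic)
Product: 11 methyl 2-[2-(allyloxy)-3,5-bis(benzyloxy)-6-formylphenoxy]-2-phenylacetate (racemic)
Conditions: K2CO3, DMF, rt
Reagents that add atoms: none
Why: SN2 O-alkylation (Williamson) of the phenoxide with the activated α-bromo ester should proceed at room temperature, where the mild carbonate base does not trigger aldol closure onto the electron-rich formyl group, and the new stereocentre (future C2) is formed as a racemate that is erased later.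

Step 7
Reactants: 11 methyl 2-[2-(allyloxy)-3,5-bis(benzyloxy)-6-formylphenoxy]-2-phenylacetate (racemic)
Product: 12 2-[2-(allyloxy)-3,5-bis(benzyloxy)-6-(hydroxymethyl)phenoxy]-2-phenylethan-1-ol (racemic)
Conditions: LiAlH4, THF, 0 °C; then H2O, aq. NaOH
Reagents that add atoms: none
Why: Hydride reduction brings the ester and the aldehyde to the same alcohol level so that both can be oxidised together, while ethers and the isolated alkene are inert and the basic work-up protects the acid-labile benzylic alcohol.

Step 8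
Reactants: 12 2-[2-(allyloxy)-3,5-bis(benzyloxy)-6-(hydroxymethyl)phenoxy]-2-phenylethan-1-ol (racemic)
Product: 13 3-(allyloxy)-4,6-bis(benzyloxy)-2-(2-oxo-1-phenylethoxy)benzaldehyde (racemic)
Conditions: Dess–Martin periodinane, NaHCO3, CH2Cl2, 0 °C to rt; crude product used at once
Reagents that add atoms: none
Why: Dess–Martin oxidation converts both primary alcohols to aldehydes under buffered, amine-free conditions, which should avoid enolisation and aldol closure of the α-aryloxy aldehyde and ionisation of the very electron-rich benzylic alcohol.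

Step 9
Reactants: 13 3-(allyloxy)-4,6-bis(benzyloxy)-2-(2-oxo-1-phenylethoxy)benzaldehyde (racemic)
Product: 14 8-(allyloxy)-5,7-bis(benzyloxy)-2-phenylchromane-3,4-diol (stereoisomer mixture)
Conditions: SmI2 (2.5 equiv, 0.1 M in THF), THF, −78 °C to rt, slow addition of 13 to 0.01 M final concentration; then aq. potassium sodium tartrate
Reagents that add atoms: none
Why: Divalent samarium should transfer an electron first to the conjugated aryl aldehyde, and the samarium-bound benzylic ketyl at C4 then adds to the samarium-coordinated aliphatic formyl carbon C3, after which a second electron and protonation on work-up give the diol. The closest known reaction type is the SmI2-mediated intramolecular pinacol coupling of 1,6-dialdehydes to cyclic cis-1,2-diols. Ring C is closed in a 6-exo-trig mode, the C3 carbonyl lying outside the new ring O1–C2–C3–C4–C4a–C8a. The new stereocentres C3 and C4 should be set mainly cis by chelation of both oxygens to trivalent samarium, but no control is needed because C2, C3 and C4 all become sp2 in the next step. The selectivity required is chemoselectivity: ring closure must outrun reductive loss of the α-aryloxy group, simple reduction of either aldehyde and intermolecular coupling. This is secured by the easier reduction of the aryl aldehyde, by the ortho tether that holds C3 next to the ketyl, and by slow addition at low temperature and high dilution.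

Step 10
Reactants: 14 8-(allyloxy)-5,7-bis(benzyloxy)-2-phenylchromane-3,4-diol (stereoisomer mixture)
Product: 16 8-(allyloxy)-5,7-bis(benzyloxy)-3-hydroxy-2-phenyl-4H-chromen-4-one, via flavan-3,4-dione 15 (not isolated)
Conditions: IBX (2.5 equiv), DMSO, rt; then Et3N (cat.)
Reagents that add atoms: none
Why: IBX oxidation of a 1,2-diol gives the 1,2-dione without C–C cleavage in two two-electron oxidations, and the dione, whose H-2 is benzylic and flanked by O1 and the C3 ketone, should tautomerise to the conjugated 4-pyranone (the flavonol), converging all stereoisomers to one achiral product.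

Step 11
Reactants: 16 8-(allyloxy)-5,7-bis(benzyloxy)-3-hydroxy-2-phenyl-4H-chromen-4-one
Product: 17 8-(allyloxy)-5,7-bis(benzyloxy)-3-methoxy-2-phenyl-4H-chromen-4-one
Conditions: MeI, K2CO3, acetone, reflux
Reagents that add atoms: iodomethane, CI
Why: Williamson O-methylation of the acidic 3-enol, the only free hydroxyl in the molecule, fixes the 3-methoxy group.

Step 12
Reactants: 17 8-(allyloxy)-5,7-bis(benzyloxy)-3-methoxy-2-phenyl-4H-chromen-4-one
Product: 18 5,7-bis(benzyloxy)-8-hydroxy-3-methoxy-2-phenyl-4H-chromen-4-one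
Conditions: Pd(PPh3)4 (5 mol %), morpholine, THF, rt
Reagents that add atoms: none
Why: Tsuji–Trost-type deallylation, in which zerovalent palladium ionises the allyl aryl ether to a π-allyl complex that morpholine traps, should free only O8 and leave the benzyl ethers and the enol methyl ether untouched.

Step 13
Reactants: 18 5,7-bis(benzyloxy)-8-hydroxy-3-methoxy-2-phenyl-4H-chromen-4-one; 19 (R)-2-methylbutanoic acid
Product: 21 5,7-bis(benzyloxy)-3-methoxy-4-oxo-2-phenyl-4H-chromen-8-yl (2R)-2-methylbutanoate, via O-acylisourea 20 (not isolated)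
Conditions: DCC, DMAP (cat.), CH2Cl2, 0 °C to rt
Reagents that add atoms: none
Why: Steglich esterification acylates the single free phenol through the DMAP-activated O-acylisourea under nearly neutral conditions that should not enolise the α-branched acyl group, so the R centre bought with 19 is carried over unchanged.

Step 14
Reactants: 21 5,7-bis(benzyloxy)-3-methoxy-4-oxo-2-phenyl-4H-chromen-8-yl (2R)-2-methylbutanoate
Product: 22 5,7-dihydroxy-3-methoxy-4-oxo-2-phenyl-4H-chromen-8-yl (2R)-2-methylbutanoate
Conditions: H2 (1 atm), 10% Pd/C, EtOAc, rt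
Reagents that add atoms: none
Why: Catalytic hydrogenolysis cleaves both benzyl aryl ethers under neutral conditions that should prevent acyl migration from O8 to O7 and leave the tetrasubstituted pyranone double bond, the aryl ester and the stereocentre intact.

Compound list
1 | 3,5-bis(benzyloxy)phenol | Oc1cc(OCc2ccccc2)cc(OCc2ccccc2)c1 | starting material
2 | 1,3-bis(benzyloxy)-5-(methoxymethoxy)benzene | COCOc1cc(OCc2ccccc2)cc(OCc2ccccc2)c1 | intermediate
3 | [2,4-bis(benzyloxy)-6-(methoxymethoxy)phenyl]lithium | [Li]c1c(OCOC)cc(OCc2ccccc2)cc1OCc1ccccc1 | intermediate (not isolated)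
4 | dimethyl [2,4-bis(benzyloxy)-6-(methoxymethoxy)phenyl]boronate | COB(OC)c1c(OCOC)cc(OCc2ccccc2)cc1OCc1ccccc1 | intermediate (not isolated)
5 | 2,4-bis(benzyloxy)-6-(methoxymethoxy)phenol | Oc1c(OCOC)cc(OCc2ccccc2)cc1OCc1ccccc1 | intermediate
6 | 2-(allyloxy)-1,5-bis(benzyloxy)-3-(methoxymethoxy)benzene | C=CCOc1c(OCOC)cc(OCc2ccccc2)cc1OCc1ccccc1 | intermediate
7 | 2-(allyloxy)-3,5-bis(benzyloxy)phenol | C=CCOc1c(O)cc(OCc2ccccc2)cc1OCc1ccccc1 | intermediate
8 | 2-(allyloxy)-3,5-bis(benzyloxy)-6-(hydroxymethyl)phenol | C=CCOc1c(O)c(CO)c(OCc2ccccc2)cc1OCc1ccccc1 | intermediate (not isolated)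
9 | 3-(allyloxy)-4,6-bis(benzyloxy)-2-hydroxybenzaldehyde | C=CCOc1c(O)c(C=O)c(OCc2ccccc2)cc1OCc1ccccc1 | intermediate
10 | methyl 2-bromo-2-phenylacetate (racemic) | COC(=O)C(Br)c1ccccc1 | starting material
11 | methyl 2-[2-(allyloxy)-3,5-bis(benzyloxy)-6-formylphenoxy]-2-phenylacetate (racemic) | COC(=O)C(Oc1c(C=O)c(OCc2ccccc2)cc(OCc2ccccc2)c1OCC=C)c1ccccc1 | intermediate
12 | 2-[2-(allyloxy)-3,5-bis(benzyloxy)-6-(hydroxymethyl)phenoxy]-2-phenylethan-1-ol (racemic) | OCC(Oc1c(CO)c(OCc2ccccc2)cc(OCc2ccccc2)c1OCC=C)c1ccccc1 | intermediate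
13 | 3-(allyloxy)-4,6-bis(benzyloxy)-2-(2-oxo-1-phenylethoxy)benzaldehyde (racemic) | O=CC(Oc1c(C=O)c(OCc2ccccc2)cc(OCc2ccccc2)c1OCC=C)c1ccccc1 | intermediate
14 | 8-(allyloxy)-5,7-bis(benzyloxy)-2-phenylchromane-3,4-diol (stereoisomer mixture) | OC1C(O)c2c(OCc3ccccc3)cc(OCc3ccccc3)c(OCC=C)c2OC1c1ccccc1 | intermediate
15 | 8-(allyloxy)-5,7-bis(benzyloxy)-2-phenylchromane-3,4-dione | O=C1C(=O)c2c(OCc3ccccc3)cc(OCc3ccccc3)c(OCC=C)c2OC1c1ccccc1 | intermediate (not isolated)
16 | 8-(allyloxy)-5,7-bis(benzyloxy)-3-hydroxy-2-phenyl-4H-chromen-4-one | O=c1c(O)c(-c2ccccc2)oc2c(OCC=C)c(OCc3ccccc3)cc(OCc3ccccc3)c12 | intermediate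
17 | 8-(allyloxy)-5,7-bis(benzyloxy)-3-methoxy-2-phenyl-4H-chromen-4-one | COc1c(-c2ccccc2)oc2c(OCC=C)c(OCc3ccccc3)cc(OCc3ccccc3)c2c1=O | intermediate
18 | 5,7-bis(benzyloxy)-8-hydroxy-3-methoxy-2-phenyl-4H-chromen-4-one | COc1c(-c2ccccc2)oc2c(O)c(OCc3ccccc3)cc(OCc3ccccc3)c2c1=O | intermediate
19 | (R)-2-methylbutanoic acid | CC[C@@H](C)C(=O)O | starting material
20 | O-[(2R)-2-methylbutanoyl]-N,N'-dicyclohexylisourea | CC[C@@H](C)C(=O)OC(=NC1CCCCC1)NC1CCCCC1 | intermediate (not isolated)
21 | 5,7-bis(benzyloxy)-3-methoxy-4-oxo-2-phenyl-4H-chromen-8-yl (2R)-2-methylbutanoate | CC[C@@H](C)C(=O)Oc1c(OCc2ccccc2)cc(OCc2ccccc2)c2c(=O)c(OC)c(-c3ccccc3)oc12 | intermediate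
22 | 5,7-dihydroxy-3-methoxy-4-oxo-2-phenyl-4H-chromen-8-yl (2R)-2-methylbutanoate | CC[C@@H](C)C(=O)Oc1c(O)cc(O)c2c(=O)c(OC)c(-c3ccccc3)oc12 | target

Total step count: 14
Longest linear sequence: 14 steps (1 to 22)

Steps most likely to fail

Step 9. Electron transfer to the aliphatic aldehyde followed by expulsion of the aryloxide, simple reduction of either formyl group, intermolecular coupling, or aldol closure of the labile dialdehyde before it meets the reductant would all divert material from ring closure. The fallback sets out from 9 and comes back at 17, closing ring C through O1–C2 instead. Compound 9 is treated with excess methoxymethyllithium (Bu3SnCH2OMe, n-BuLi, THF, −78 °C) to give 2-(allyloxy)-3,5-bis(benzyloxy)-6-(1-hydroxy-2-methoxyethyl)phenol F1. MnO2 in CH2Cl2 oxidises the benzylic carbinol to 1-[3-(allyloxy)-4,6-bis(benzyloxy)-2-hydroxyphenyl]-2-methoxyethan-1-one F2. Benzoyl chloride in pyridine gives 2-(allyloxy)-3,5-bis(benzyloxy)-6-(methoxyacetyl)phenyl benzoate F3. LiHMDS in THF brings about the Baker–Venkataraman acyl shift to 1-[3-(allyloxy)-4,6-bis(benzyloxy)-2-hydroxyphenyl]-2-methoxy-3-phenylpropane-1,3-dione F4. Cyclodehydration (AcOH, catalytic H2SO4) then gives 17.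

Step 2. Lithiation at the position between the two benzyloxy groups, or at a benzylic CH2 with subsequent Wittig rearrangement, would erode the regiochemistry of oxygenation. The fallback sets out from 1 and comes back at 5, with the position fixed by an ortho-specific formylation. Compound 1 is formylated (MgCl2, Et3N, (CH2O)n, MeCN, reflux) to 2,4-bis(benzyloxy)-6-hydroxybenzaldehyde F5. The phenol is protected (NaH, MOMCl, DMF) as 2,4-bis(benzyloxy)-6-(methoxymethoxy)benzaldehyde F6. Baeyer–Villiger oxidation with mCPBA in CH2Cl2 gives 2,4-bis(benzyloxy)-6-(methoxymethoxy)phenyl formate F7, and methanolysis (K2CO3, MeOH) gives 5.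

Step 10. The second oxidation may stall, the flavonol enol may be over-oxidised, or the electron-rich benzylic C4 position may ionise. The fallback sets out from 14 and comes back at 16, oxidising the two carbinols one at a time. DDQ in CH2Cl2 at rt oxidises only the benzylic C4 alcohol by hydride abstraction to give 8-(allyloxy)-5,7-bis(benzyloxy)-3-hydroxy-2-phenylchroman-4-one F8. The α-ketol is then oxidised with Cu(OAc)2 in aqueous AcOH at 80 °C to dione 15, which enolises to 16.

Further compounds
F1 | step 9 | 2-(allyloxy)-3,5-bis(benzyloxy)-6-(1-hydroxy-2-methoxyethyl)phenol | COCC(O)c1c(O)c(OCC=C)c(OCc2ccccc2)cc1OCc1ccccc1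
F2 | step 9 | 1-[3-(allyloxy)-4,6-bis(benzyloxy)-2-hydroxyphenyl]-2-methoxyethan-1-one | COCC(=O)c1c(O)c(OCC=C)c(OCc2ccccc2)cc1OCc1ccccc1
F3 | step 9 | 2-(allyloxy)-3,5-bis(benzyloxy)-6-(methoxyacetyl)phenyl benzoate | COCC(=O)c1c(OC(=O)c2ccccc2)c(OCC=C)c(OCc2ccccc2)cc1OCc1ccccc1
F4 | step 9 | 1-[3-(allyloxy)-4,6-bis(benzyloxy)-2-hydroxyphenyl]-2-methoxy-3-phenylpropane-1,3-dione | COC(C(=O)c1ccccc1)C(=O)c1c(O)c(OCC=C)c(OCc2ccccc2)cc1OCc1ccccc1
F5 | step 2 | 2,4-bis(benzyloxy)-6-hydroxybenzaldehyde | O=Cc1c(O)cc(OCc2ccccc2)cc1OCc1ccccc1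
F6 | step 2 | 2,4-bis(benzyloxy)-6-(methoxymethoxy)benzaldehyde | COCOc1cc(OCc2ccccc2)cc(OCc2ccccc2)c1C=O
F7 | step 2 | 2,4-bis(benzyloxy)-6-(methoxymethoxy)phenyl formate | COCOc1cc(OCc2ccccc2)cc(OCc2ccccc2)c1OC=O
F8 | step 10 | 8-(allyloxy)-5,7-bis(benzyloxy)-3-hydroxy-2-phenylchroman-4-one | O=C1c2c(OCc3ccccc3)cc(OCc3ccccc3)c(OCC=C)c2OC(c2ccccc2)C1O
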